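**Strategy.** The target is the ring hemiacetal (O1–C2) of an aroylmalonaldehyde in which the second aldehyde carbon has become the benzylic carbinol. The route rests on cutting the bond between that carbinol carbon and the 4-hydroxyphenyl ring. In a 3-formylchromone, C2 is stored as the enol-ether carbon of the 4-pyranone ring (O1–C2=C3) and only the exocyclic CHO on C3 is free; a chiral titanium–H8-BINOLate catalyst transfers a 4-(benzyloxy)phenyl group from an aryltitanium reagent to it. One operation joins both halves and sets the only configurationally stable stereocentre. Hydroxide then opens the pyranone, reclosure gives the lactol with C3 and C2 under thermodynamic control, and hydrogenolysis finishes.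

Key step: step 5

Remark: 1 and the THF solution of 8 are taken as commercial; C2 (hemiacetal) and C3 (between the C4 ketone and C2) equilibrate through the ring-opened β-keto aldehyde, so the route assumes that the target, the 2,3-trans lactol with C2–OH, the C3 side chain and the aryl group all equatorial on a hydrogen-bonded chair, is the thermodynamic isomer.

**Step 1**
Reactants: 1 1-(2,4,6-trihydroxy-3-methylphenyl)ethan-1-one
Product: 2 1-[4,6-bis(benzyloxy)-2-hydroxy-3-methylphenyl]ethan-1-one
Conditions: BnBr (2.05 equiv), K2CO3 (2.2 equiv), DMF, rt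
Reagents that add atoms: benzyl bromide, BrCc1ccccc1
Why: Williamson ether synthesis in which the 4-OH (para to the acetyl group, most acidic) reacts first and then the less hindered of the two chelated ortho-OH groups (the one next to ring H), so the OH flanked by acetyl and methyl should stay free.

**Step 2**
Reactants: 2 1-[4,6-bis(benzyloxy)-2-hydroxy-3-methylphenyl]ethan-1-one
Product: 4 1-[2,4-bis(benzyloxy)-3,6-dihydroxy-5-methylphenyl]ethan-1-one, via potassium aryl sulfate 3 (not isolated)
Conditions: K2S2O8, aq. KOH, pyridine, 0 °C → rt; then aq. HCl, 70 °C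
Reagents that add atoms: potassium peroxodisulfate, [K+].[K+].[O-]S(=O)(=O)OOS(=O)(=O)[O-]
Why: Elbs persulfate oxidation, in which the phenoxide attacks the peroxide O–O bond through its para carbon (the only free ring position) to give aryl sulfate 3, which dilute acid hydrolyses to the quinol, as is established for 2-hydroxy-4,6-dialkoxyacetophenones.

**Step 3**
Reactants: 4 1-[2,4-bis(benzyloxy)-3,6-dihydroxy-5-methylphenyl]ethan-1-one
Product: 5 1-[2,4-bis(benzyloxy)-6-hydroxy-3-methoxy-5-methylphenyl]ethan-1-one
Conditions: MeI (1.1 equiv), K2CO3 (1.1 equiv), acetone, rt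
Reagents that add atoms: iodomethane, CI
Why: Selective Williamson methylation, since the new 3-OH is free whereas the 6-OH is locked in a hydrogen bond to the acetyl group and shielded by the neighbouring methyl group, so one equivalent of MeI should alkylate only the former.

**Step 4**
Reactants: 5 1-[2,4-bis(benzyloxy)-6-hydroxy-3-methoxy-5-methylphenyl]ethan-1-one
Product: 7 5,7-bis(benzyloxy)-6-methoxy-8-methyl-4-oxo-4H-chromene-3-carbaldehyde, via chromonyl iminium chloride 6 (not isolated)
Conditions: POCl3 (3 equiv), DMF, 0 → 50 °C; then ice-water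
Reagents that add atoms: N,N-dimethylformamide, CN(C)C=O; water, O
Why: Vilsmeier–Haack reaction of a 2-hydroxyacetophenone (double C-formylation of the acetyl methyl group, ring closure by the only free phenol with loss of dimethylamine, hydrolysis of iminium salt 6), which fixes the 8-methyl/6-methoxy pattern because the ring can close only on the OH next to the methyl group.

**Step 5**
Reactants: 7 5,7-bis(benzyloxy)-6-methoxy-8-methyl-4-oxo-4H-chromene-3-carbaldehyde; 8 [4-(benzyloxy)phenyl]magnesium bromide
Product: 10 5,7-bis(benzyloxy)-3-{(R)-[4-(benzyloxy)phenyl](hydroxy)methyl}-6-methoxy-8-methyl-4H-chromen-4-one, via aryltitanium triisopropoxide 9 (not isolated)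
Conditions: 8 (1.5 equiv), ClTi(OiPr)3 (1.6 equiv), THF–CH2Cl2, −78 → 0 °C; (R)-3-(3,5-diphenylphenyl)-H8-BINOL (5 mol%), slow addition of 7, CH2Cl2, 0 °C; then H2O
Reagents that add atoms: none
Why: Transmetalation of 8 with ClTi(OiPr)3 gives the non-basic aryltitanium 9, whose aryl group is transferred to the titanium-bound formyl group of 7 inside the chiral titanium–H8-BINOLate complex (1,2-addition through a four-centre Ti–C/C=O transition state). The closest known reaction type is the titanium–BINOLate-catalysed enantioselective aryl transfer from aryltitanium triisopropoxides to aromatic and α,β-unsaturated aldehydes. No ring is closed in this step. The new stereocentre, the carbinol carbon (R by CIP in 10 because the chromen-3-yl group outranks the aryl group, and identical in space to the S centre of the target), is set by the ligand, which must deliver the aryl group to the Re face of the CHO group (O > C3 > H); the (R)-ligand is expected to do so by analogy with simple aryl aldehydes, and its antipode is used if the sense turns out reversed. The step needs 1,2-selectivity for the formyl group over conjugate attack at C2 and over the C4 ketone, which the oxophilic, weakly nucleophilic aryltitanium and the vinylogous-ester character of C2/C4 should secure. It also needs the catalysed path to outrun a chelation-assisted background addition, which is why 7 is added slowly at 0 °C.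

**Step 6**
Reactants: 10 5,7-bis(benzyloxy)-3-{(R)-[4-(benzyloxy)phenyl](hydroxy)methyl}-6-methoxy-8-methyl-4H-chromen-4-one
Product: 12 (2S,3R)-5,7-bis(benzyloxy)-3-{(S)-[4-(benzyloxy)phenyl](hydroxy)methyl}-2-hydroxy-6-methoxy-8-methyl-2,3-dihydro-4H-chromen-4-one, via ring-opened dilithium enolate 11 (not isolated)
Conditions: LiOH·H2O (2.5 equiv), THF–H2O (3:1), 0 °C; then AcOH to pH 6, 0 °C; extraction, equilibration in wet EtOAc at rt, crystallisation
Reagents that add atoms: lithium hydroxide, [Li+].[OH-]
Why: Alkaline ring-opening of a chromone (oxa-Michael addition of hydroxide at C2, then loss of the phenoxide) gives the stabilised enolate 11, which cannot undergo retro-aldol cleavage, and careful neutralisation recloses the o-hydroxyaryl β-keto aldehyde to the hemiacetal, while C3 (through the enol) and C2 (through ring–chain tautomerism) equilibrate and should settle in the all-equatorial 2,3-trans arrangement dictated by the fixed carbinol centre.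

**Step 7**
Reactants: 12 (2S,3R)-5,7-bis(benzyloxy)-3-{(S)-[4-(benzyloxy)phenyl](hydroxy)methyl}-2-hydroxy-6-methoxy-8-methyl-2,3-dihydro-4H-chromen-4-one
Product: 13 (2S,3R)-2,5,7-trihydroxy-3-[(S)-hydroxy(4-hydroxyphenyl)methyl]-6-methoxy-8-methyl-2,3-dihydro-4H-chromen-4-one
Conditions: H2 (1 atm), 10% Pd/C, EtOAc, rt
Reagents that add atoms: none
Why: Catalytic hydrogenolysis of the three aryl benzyl ethers under neutral conditions, in which the lactol, the β-hydroxy ketone and the secondary benzylic alcohol should be left untouched in the absence of acid and no stereocentre is affected.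

**Compound list**

1 | 1-(2,4,6-trihydroxy-3-methylphenyl)ethan-1-one | CC(=O)c1c(O)cc(O)c(C)c1O | starting material
2 | 1-[4,6-bis(benzyloxy)-2-hydroxy-3-methylphenyl]ethan-1-one | CC(=O)c1c(OCc2ccccc2)cc(OCc2ccccc2)c(C)c1O | intermediate
3 | potassium 3-acetyl-2,6-bis(benzyloxy)-4-hydroxy-5-methylphenyl sulfate | CC(=O)c1c(OCc2ccccc2)c(OS(=O)(=O)[O-])c(OCc2ccccc2)c(C)c1O.[K+] | intermediate
4 | 1-[2,4-bis(benzyloxy)-3,6-dihydroxy-5-methylphenyl]ethan-1-one | CC(=O)c1c(OCc2ccccc2)c(O)c(OCc2ccccc2)c(C)c1O | intermediate
5 | 1-[2,4-bis(benzyloxy)-6-hydroxy-3-methoxy-5-methylphenyl]ethan-1-one (free OH between acetyl and methyl) | CC(=O)c1c(OCc2ccccc2)c(OC)c(OCc2ccccc2)c(C)c1O | intermediate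
6 | N-{[5,7-bis(benzyloxy)-6-methoxy-8-methyl-4-oxo-4H-chromen-3-yl]methylidene}-N-methylmethanaminium chloride | COc1c(OCc2ccccc2)c(C)c2OC=C(C=[N+](C)C)C(=O)c2c1OCc1ccccc1.[Cl-] | intermediate
7 | 5,7-bis(benzyloxy)-6-methoxy-8-methyl-4-oxo-4H-chromene-3-carbaldehyde | COc1c(OCc2ccccc2)c(C)c2OC=C(C=O)C(=O)c2c1OCc1ccccc1 | intermediate
8 | [4-(benzyloxy)phenyl]magnesium bromide (THF solution) | Br[Mg]c1ccc(OCc2ccccc2)cc1 | starting material
9 | [4-(benzyloxy)phenyl]tri(propan-2-yloxy)titanium | CC(C)O[Ti](OC(C)C)(OC(C)C)c1ccc(OCc2ccccc2)cc1 | intermediate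
10 | 5,7-bis(benzyloxy)-3-{(R)-[4-(benzyloxy)phenyl](hydroxy)methyl}-6-methoxy-8-methyl-4H-chromen-4-one | COc1c(OCc2ccccc2)c(C)c2OC=C([C@H](O)c3ccc(OCc4ccccc4)cc3)C(=O)c2c1OCc1ccccc1 | intermediate
11 | dilithium (3R)-2-[4,6-bis(benzyloxy)-5-methoxy-3-methyl-2-oxidobenzoyl]-3-[4-(benzyloxy)phenyl]-3-hydroxyprop-1-en-1-olate (enolate geometry not defined) | [Li+].[Li+].[O-]C=C(C(=O)c1c([O-])c(C)c(OCc2ccccc2)c(OC)c1OCc1ccccc1)[C@H](O)c1ccc(OCc2ccccc2)cc1 | intermediate
12 | (2S,3R)-5,7-bis(benzyloxy)-3-{(S)-[4-(benzyloxy)phenyl](hydroxy)methyl}-2-hydroxy-6-methoxy-8-methyl-2,3-dihydro-4H-chromen-4-one | COc1c(OCc2ccccc2)c(C)c2c(c1OCc1ccccc1)C(=O)[C@H]([C@H](O)c1ccc(OCc3ccccc3)cc1)[C@@H](O)O2 | intermediate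
13 | (2S,3R)-2,5,7-trihydroxy-3-[(S)-hydroxy(4-hydroxyphenyl)methyl]-6-methoxy-8-methyl-2,3-dihydro-4H-chromen-4-one | COc1c(O)c(C)c2c(c1O)C(=O)[C@H]([C@H](O)c1ccc(O)cc1)[C@@H](O)O2 | target

**Step count and risks**

Total step count: 7. Longest linear sequence: 7 steps (1 → 13); fragment 8 enters at step 5.

Steps most likely to fail:

1. Step 5. The formyl and C4 carbonyl oxygens can bind titanium together, so a chelation-assisted uncatalysed aryl transfer may erode the enantioselectivity, and attack of aryl or alkoxide at C2 may compete with 1,2-addition. The fallback sets out from 7 and 8. The organocerium reagent made from 8 and CeCl3 (THF, −78 °C) should add cleanly to the formyl group and give the racemic carbinol 5,7-bis(benzyloxy)-3-{[4-(benzyloxy)phenyl](hydroxy)methyl}-6-methoxy-8-methyl-4H-chromen-4-one F1. MnO2 (CH2Cl2, rt) should oxidise it to the ketone 5,7-bis(benzyloxy)-3-[4-(benzyloxy)benzoyl]-6-methoxy-8-methyl-4H-chromen-4-one F2. A Corey–Bakshi–Shibata reduction (Me-CBS oxazaborolidine, BH3·SMe2, THF, −20 °C) then relies on the electronic difference between the electron-rich aryl and the electron-poor chromenyl group; the catalyst enantiomer is chosen to deliver hydride to the Si face of the ketone (O > chromen-3-yl > aryl). This comes back to the route at 10.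

2. Step 6. On neutralisation the open β-keto aldehyde may reclose with loss of water back to chromone 10, C3 may fail to equilibrate fully so that epimer mixtures persist, and base-induced loss of water from the aldol unit is a further drain. The fallback sets out from 10 and uses the same ring opening, but changes the isolation to a thermodynamic capture in a temporary ring. The cold, just-neutralised extract is stirred with phenylboronic acid and MgSO4 in CH2Cl2, which should drain the lactol from all equilibria as the cyclic phenylboronate of 12 F3. In this trans-fused 1,3,2-dioxaborinane the C2 oxygen, the C3 side chain and the aryl group are all equatorial, so the desired C3/C2 configuration is expected to be strongly preferred. F3 is purified, and exchange with pinacol (THF, rt) removes the boron and comes back to the route at 12.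

3. Step 2. The electron-rich phenoxide may be over-oxidised while conversion stays incomplete, and the poor solubility of its potassium salt worsens both. The fallback sets out from 2. NBS (MeCN, 0 °C) should brominate the only free ring position to give 1-[2,4-bis(benzyloxy)-3-bromo-6-hydroxy-5-methylphenyl]ethan-1-one F4. A copper-catalysed methoxylation (NaOMe, CuI cat., DMF–MeOH, 100 °C) then replaces bromine by methoxy and comes back to the route at 5, bypassing 3 and 4.

**Further compounds**

F1 | step 5 | 5,7-bis(benzyloxy)-3-{[4-(benzyloxy)phenyl](hydroxy)methyl}-6-methoxy-8-methyl-4H-chromen-4-one (racemic) | COc1c(OCc2ccccc2)c(C)c2OC=C(C(O)c3ccc(OCc4ccccc4)cc3)C(=O)c2c1OCc1ccccc1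
F2 | step 5 | 5,7-bis(benzyloxy)-3-[4-(benzyloxy)benzoyl]-6-methoxy-8-methyl-4H-chromen-4-one | COc1c(OCc2ccccc2)c(C)c2OC=C(C(=O)c3ccc(OCc4ccccc4)cc3)C(=O)c2c1OCc1ccccc1
F3 | step 6 | cyclic phenylboronate of 12 (boron bridges the C2 oxygen and the carbinol oxygen; trans-fused 1,3,2-dioxaborinane; 2S,3R and S carbinol carbon as in 12) | COc1c(OCc2ccccc2)c(C)c2c(c1OCc1ccccc1)C(=O)[C@@H]1[C@@H](c3ccc(OCc4ccccc4)cc3)OB(c3ccccc3)O[C@H]1O2
F4 | step 2 | 1-[2,4-bis(benzyloxy)-3-bromo-6-hydroxy-5-methylphenyl]ethan-1-one | CC(=O)c1c(OCc2ccccc2)c(Br)c(OCc2ccccc2)c(C)c1O
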